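**Plan**

1. Retrosynthetic cuts, in order: the oxirane C–O bonds (back to a C2=C3 alkene and a C1 carbinol), the two senecioate C–O bonds, C7–C9 (2-iodoalkene + aldehyde), the ring bond C1–C6 (back to an open-chain 1,6-dialdehyde), C2=C3 (Z-olefination) and C5–C7 (conjugate alkynylation).
2. Enabling feature: C1(=O)–C6H(O-acyl) is an acyloin pair, and C1 is flanked by the C2–C3 oxirane, the retron of a cis C2=C3 alkene. Both carbons can therefore be aldehydes of one chain that the (Z)-alkene holds face to face, and after coupling C1 is the only allylic carbinol, so it alone is oxidised to the ketone.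
3. Forward order: C3–C6 enal + alkyne (C7, C8), then Z-olefination (adds C1, C2 and the methyl), hydroiodination, dialdehyde, the six-membered ring (the only carbocycle), side chain C9–C12, both esters, and the oxirane last.
4. Stereochemistry: C5 from the Rh/bisphosphine catalyst; C6 in the ring closure (anti to the C5 substituent, also the thermodynamic epimer); C9 from the chiral Cr catalyst; C2/C3 by hydroxyl-directed epoxidation from a C1 carbinol that the Luche reduction places cis to the C5 side chain and that is then oxidised away.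

Key step: step 8

Remark on locants: C1 = ring C=O, C2 = C(CH3)–O, C3 = CH–O, C4 = CH2, C5 = CH bearing the side chain, C6 = CH–O-acyl; side chain C7(=C8H2)–C9H(O-acyl)–C10H2–C11H=C12(CH3)2. CIP descriptors at C5 change along the route only because substituent priorities change.

Assumption: the sense of induction of the two catalyst-controlled steps is not predicted here; the ligand antipode that gives (S)-5 in step 2 and (3R)-17 in step 11 is used, written as (R)-DTBM-SEGPHOS and (S)-N-[2-(4-isopropyl-4,5-dihydrooxazol-2-yl)-6-methylphenyl]methanesulfonamide.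

**Step 1**
Reactants: 1 (2Z)-but-2-ene-1,4-diyl diacetate; 2 (2E)-but-2-enal
Product: 3 (2E)-4-oxobut-2-en-1-yl acetate
Conditions: second-generation Hoveyda–Grubbs catalyst RuCl2(H2IMes)(=CH-C6H4-2-OiPr) (2 mol %), excess 2, CH2Cl2, 40 °C
Reagents that add atoms: none
Why: Olefin cross-metathesis of a reactive allylic diacetate with an electron-poor enal favours the cross product and should give the (E)-enal under thermodynamic control; no stereocentre is formed.

**Step 2**
Reactants: 3 (2E)-4-oxobut-2-en-1-yl acetate; 4 ethynyltri(propan-2-yl)silane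
Product: 5 (2S)-2-(2-oxoethyl)-4-[tri(propan-2-yl)silyl]but-3-yn-1-yl acetate
Conditions: [Rh(OAc)(C2H4)2]2 (2.5 mol %), (R)-DTBM-SEGPHOS (6 mol %), MeOH, 40 °C
Reagents that add atoms: none
Why: Rhodium-catalysed asymmetric conjugate alkynylation of an enal adds the alkynyl–rhodium species to one enantioface of the β-carbon, which sets C5 under ligand control, while the bulky silyl group suppresses alkyne dimerisation.

**Step 3**
Reactants: 5 (2S)-2-(2-oxoethyl)-4-[tri(propan-2-yl)silyl]but-3-yn-1-yl acetate; 6 ethyl 2-[bis(2,2,2-trifluoroethoxy)phosphoryl]propanoate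
Product: 7 ethyl (2Z,5S)-5-[(acetyloxy)methyl]-2-methyl-7-[tri(propan-2-yl)silyl]hept-2-en-6-ynoate
Conditions: KN(SiMe3)2, 18-crown-6, THF, −78 °C
Reagents that add atoms: none
Why: Still–Gennari olefination with the electron-poor bis(trifluoroethyl) phosphonate under dissociating conditions should give the (Z)-2-methyl enoate, which places C1 and C4 cis as the ring requires; C5 is not touched.

**Step 4**
Reactants: 7 ethyl (2Z,5S)-5-[(acetyloxy)methyl]-2-methyl-7-[tri(propan-2-yl)silyl]hept-2-en-6-ynoate
Product: 8 ethyl (2Z,5S)-5-[(acetyloxy)methyl]-2-methylhept-2-en-6-ynoate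
Conditions: Bu4NF, AcOH (1:1), THF, 0 °C to rt
Reagents that add atoms: none
Why: Fluoride-induced protodesilylation of the alkynyl C–Si bond, buffered with acetic acid so that the acetate and the (Z)-enoate should survive.

**Step 5**
Reactants: 8 ethyl (2Z,5S)-5-[(acetyloxy)methyl]-2-methylhept-2-en-6-ynoate
Product: 10 ethyl (2Z,5R)-5-[(acetyloxy)methyl]-6-iodo-2-methylhepta-2,6-dienoate, via alkenylborane 9 (not isolated)
Conditions: B-iodo-9-BBN, pentane/CH2Cl2, −20 °C; then AcOH, 0 °C
Reagents that add atoms: B-iodo-9-borabicyclo[3.3.1]nonane, IB1C2CCCC1CCC2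
Why: Haloboration–protodeboration (Markovnikov hydroiodination): syn addition of B–I puts iodine on the internal carbon C7 and boron on C8, and acetic acid cleaves the C–B bond to leave the 2-iodo-1-alkene; the electron-poor enoate alkene does not react.

**Step 6**
Reactants: 10 ethyl (2Z,5R)-5-[(acetyloxy)methyl]-6-iodo-2-methylhepta-2,6-dienoate
Product: 11 (2Z,5R)-5-(hydroxymethyl)-6-iodo-2-methylhepta-2,6-dien-1-ol
Conditions: i-Bu2AlH (6 equiv), CH2Cl2, −78 to 0 °C; Rochelle salt work-up
Reagents that add atoms: none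
Why: Hydride reduction of both esters (1,2-reduction of the enoate to the (Z)-allylic alcohol and cleavage of the acetate) frees the C1 and C6 hydroxyls in one operation; the alkenyl iodide and C5 are inert.

**Step 7**
Reactants: 11 (2Z,5R)-5-(hydroxymethyl)-6-iodo-2-methylhepta-2,6-dien-1-ol
Product: 12 (2Z,5R)-5-(1-iodoethenyl)-2-methylhex-2-enedial
Conditions: Dess–Martin periodinane (2.4 equiv), NaHCO3, CH2Cl2, 0 °C; used at once
Reagents that add atoms: none
Why: Dess–Martin oxidation of both primary alcohols under buffered, base-free conditions should give the dialdehyde without isomerising the (Z)-enal or epimerising the α-stereocentre C5.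

**Step 8**
Reactants: 12 (2Z,5R)-5-(1-iodoethenyl)-2-methylhex-2-enedial
Product: 13 (1S,2R,6R)-6-(1-iodoethenyl)-3-methylcyclohex-3-ene-1,2-diol
Conditions: SmI2 (2.5 equiv), THF (0.005 M), −78 °C; aq. NH4Cl
Reagents that add atoms: none
Why: Two single-electron transfers from divalent samarium give the ketyl radical anions of the conjugated (Z)-enal and of the saturated aldehyde, and the C1–C6 bond forms by ketyl–carbonyl (or ketyl–ketyl) coupling inside a samarium-bridged chelate, leaving a trivalent samarium cis-diolate that is protonated on work-up. The closest known reaction type is the SmI2-mediated intramolecular pinacol coupling of 1,6-dialdehydes to cis-cyclohexane-1,2-diols. The six-membered carbocycle closes in the 6-exo-trig mode (C1 ketyl carbon onto the C6 carbonyl). C6 is set anti to the C5 substituent, which sits pseudo-equatorial in the chair-like transition state and turns the O–Sm group of C6 away from the 1-iodoethenyl group; C1 is set cis to C6 by chelation of both oxygens to one samarium, and this centre is erased in step 9. The step needs carbonyl–carbonyl coupling to win over conjugate reduction, over coupling at C3 and over C–I reduction: the (Z)-C2=C3 alkene holds C1 within bonding distance of C6, coupling through C3 would give a four-membered ring, and aprotic THF at −78 °C without HMPA should leave the alkenyl iodide and the enal C=C untouched.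

**Step 9**
Reactants: 13 (1S,2R,6R)-6-(1-iodoethenyl)-3-methylcyclohex-3-ene-1,2-diol
Product: 14 (5R,6S)-6-hydroxy-5-(1-iodoethenyl)-2-methylcyclohex-2-en-1-one
Conditions: activated MnO2 (excess), CH2Cl2, rt
Reagents that add atoms: none
Why: Chemoselective allylic oxidation: only the C1 carbinol is allylic, so MnO2 should oxidise it alone and fix the ketol regiochemistry; C6 is untouched, and its trans epimer is also the thermodynamic one.

**Step 10**
Reactants: 15 4-methylpent-3-en-1-ol
Product: 16 4-methylpent-3-enal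
Conditions: Dess–Martin periodinane, NaHCO3, CH2Cl2, 0 °C; used as a solution
Reagents that add atoms: none
Why: Buffered Dess–Martin oxidation of the homoallylic alcohol gives the β,γ-unsaturated aldehyde without base, so migration of the double bond into conjugation should be avoided.

**Step 11**
Reactants: 14 (5R,6S)-6-hydroxy-5-(1-iodoethenyl)-2-methylcyclohex-2-en-1-one; 16 4-methylpent-3-enal
Product: 17 (5S,6S)-6-hydroxy-5-[(3R)-3-hydroxy-6-methylhepta-1,5-dien-2-yl]-2-methylcyclohex-2-en-1-one
Conditions: CrCl2 (10 mol %), (S)-sulfonamide ligand of the assumption line (11 mol %), Et3N (10 mol %), NiCl2(2,9-dimethyl-1,10-phenanthroline) (2 mol %), Mn powder (2 equiv), Cp2ZrCl2 (2.5 equiv), LiCl, MeCN, rt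
Reagents that add atoms: none
Why: Catalytic asymmetric Nozaki–Hiyama–Kishi reaction: nickel activates the 2-iodoalkene, the alkenyl group passes to the chiral chromium sulfonamide complex and adds to the aldehyde in preference to the ring ketone, and the ligand sets C9.

**Step 12**
Reactants: 17 (5S,6S)-6-hydroxy-5-[(3R)-3-hydroxy-6-methylhepta-1,5-dien-2-yl]-2-methylcyclohex-2-en-1-one; 18 3-methylbut-2-enoyl chloride
Product: 19 (1S,6S)-3-methyl-6-{(3R)-6-methyl-3-[(3-methylbut-2-enoyl)oxy]hepta-1,5-dien-2-yl}-2-oxocyclohex-3-en-1-yl 3-methylbut-2-enoate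
Conditions: 18 (3 equiv), pyridine, DMAP (cat.), CH2Cl2, 0 °C to rt
Reagents that add atoms: none
Why: DMAP-catalysed acylation of both secondary hydroxyls (C6 and C9) in one operation; pyridine is used instead of a trialkylamine to limit deconjugation of the acyl chloride through the vinylketene.

**Step 13**
Reactants: 19 (1S,6S)-3-methyl-6-{(3R)-6-methyl-3-[(3-methylbut-2-enoyl)oxy]hepta-1,5-dien-2-yl}-2-oxocyclohex-3-en-1-yl 3-methylbut-2-enoate
Product: 20 (1S,2S,6S)-2-hydroxy-3-methyl-6-{(3R)-6-methyl-3-[(3-methylbut-2-enoyl)oxy]hepta-1,5-dien-2-yl}cyclohex-3-en-1-yl 3-methylbut-2-enoate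
Conditions: NaBH4, CeCl3·7H2O, MeOH, −78 °C
Reagents that add atoms: none
Why: Luche reduction gives 1,2-reduction of the enone, and axial hydride delivery on the half-chair with C5 and C6 substituents equatorial should place the C1 hydroxyl pseudo-equatorial, cis to the C5 side chain and trans to the C6 ester, as in the reduction of carvone to cis-carveol.

**Step 14**
Reactants: 20 (1S,2S,6S)-2-hydroxy-3-methyl-6-{(3R)-6-methyl-3-[(3-methylbut-2-enoyl)oxy]hepta-1,5-dien-2-yl}cyclohex-3-en-1-yl 3-methylbut-2-enoate
Product: 21 (1R,2R,3S,4S,6S)-2-hydroxy-1-methyl-4-{(3R)-6-methyl-3-[(3-methylbut-2-enoyl)oxy]hepta-1,5-dien-2-yl}-7-oxabicyclo[4.1.0]heptan-3-yl 3-methylbut-2-enoate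
Conditions: VO(acac)2 (5 mol %), t-BuOOH (1.5 equiv), CH2Cl2, 0 °C to rt
Reagents that add atoms: tert-butyl hydroperoxide, CC(C)(C)OO
Why: Vanadium-catalysed hydroxyl-directed epoxidation delivers oxygen syn to the C1 hydroxyl, which sets C2 and C3 with the oxirane on the face of the C5 side chain, and it should touch only the allylic-alcohol alkene among the five C=C bonds.

**Step 15**
Reactants: 21 (1R,2R,3S,4S,6S)-2-hydroxy-1-methyl-4-{(3R)-6-methyl-3-[(3-methylbut-2-enoyl)oxy]hepta-1,5-dien-2-yl}-7-oxabicyclo[4.1.0]heptan-3-yl 3-methylbut-2-enoate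
Product: 22 (1S,3S,4S,6S)-1-methyl-4-{(3R)-6-methyl-3-[(3-methylbut-2-enoyl)oxy]hepta-1,5-dien-2-yl}-2-oxo-7-oxabicyclo[4.1.0]heptan-3-yl 3-methylbut-2-enoate
Conditions: Dess–Martin periodinane, NaHCO3, CH2Cl2, 0 °C to rt
Reagents that add atoms: none
Why: Dess–Martin oxidation of the epoxy carbinol to the ketone under neutral conditions should leave the base-sensitive α-acyloxy-α′,β′-epoxy ketone, the C6 centre and both esters intact.

**Compound list**

1 | (2Z)-but-2-ene-1,4-diyl diacetate | CC(=O)OC/C=C\COC(C)=O | starting material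
2 | (2E)-but-2-enal | C/C=C/C=O | starting material
3 | (2E)-4-oxobut-2-en-1-yl acetate | CC(=O)OC/C=C/C=O | intermediate
4 | ethynyltri(propan-2-yl)silane | C#C[Si](C(C)C)(C(C)C)C(C)C | starting material
5 | (2S)-2-(2-oxoethyl)-4-[tri(propan-2-yl)silyl]but-3-yn-1-yl acetate | O=CC[C@H](COC(C)=O)C#C[Si](C(C)C)(C(C)C)C(C)C | intermediate
6 | ethyl 2-[bis(2,2,2-trifluoroethoxy)phosphoryl]propanoate | CCOC(=O)C(C)P(=O)(OCC(F)(F)F)OCC(F)(F)F | starting material
7 | ethyl (2Z,5S)-5-[(acetyloxy)methyl]-2-methyl-7-[tri(propan-2-yl)silyl]hept-2-en-6-ynoate | CCOC(=O)/C(C)=C\C[C@H](COC(C)=O)C#C[Si](C(C)C)(C(C)C)C(C)C | intermediate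
8 | ethyl (2Z,5S)-5-[(acetyloxy)methyl]-2-methylhept-2-en-6-ynoate | CCOC(=O)/C(C)=C\C[C@H](COC(C)=O)C#C | intermediate
9 | ethyl (2Z,5R,6Z)-5-[(acetyloxy)methyl]-7-(9-borabicyclo[3.3.1]nonan-9-yl)-6-iodo-2-methylhepta-2,6-dienoate | CCOC(=O)/C(C)=C\C[C@H](COC(C)=O)/C(I)=C/B1C2CCCC1CCC2 | intermediate
10 | ethyl (2Z,5R)-5-[(acetyloxy)methyl]-6-iodo-2-methylhepta-2,6-dienoate | CCOC(=O)/C(C)=C\C[C@H](COC(C)=O)C(I)=C | intermediate
11 | (2Z,5R)-5-(hydroxymethyl)-6-iodo-2-methylhepta-2,6-dien-1-ol | OC/C(C)=C\C[C@H](CO)C(I)=C | intermediate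
12 | (2Z,5R)-5-(1-iodoethenyl)-2-methylhex-2-enedial | O=C/C(C)=C\C[C@H](C=O)C(I)=C | intermediate
13 | (1S,2R,6R)-6-(1-iodoethenyl)-3-methylcyclohex-3-ene-1,2-diol | C=C(I)[C@@H]1CC=C(C)[C@@H](O)[C@H]1O | intermediate
14 | (5R,6S)-6-hydroxy-5-(1-iodoethenyl)-2-methylcyclohex-2-en-1-one | C=C(I)[C@@H]1CC=C(C)C(=O)[C@H]1O | intermediate
15 | 4-methylpent-3-en-1-ol | CC(C)=CCCO | starting material
16 | 4-methylpent-3-enal | CC(C)=CCC=O | intermediate
17 | (5S,6S)-6-hydroxy-5-[(3R)-3-hydroxy-6-methylhepta-1,5-dien-2-yl]-2-methylcyclohex-2-en-1-one | C=C([C@@H](CC=C(C)C)O)[C@@H]1CC=C(C)C(=O)[C@H]1O | intermediate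
18 | 3-methylbut-2-enoyl chloride | CC(C)=CC(Cl)=O | starting material
19 | (1S,6S)-3-methyl-6-{(3R)-6-methyl-3-[(3-methylbut-2-enoyl)oxy]hepta-1,5-dien-2-yl}-2-oxocyclohex-3-en-1-yl 3-methylbut-2-enoate | C=C([C@@H](CC=C(C)C)OC(=O)C=C(C)C)[C@@H]1CC=C(C)C(=O)[C@H]1OC(=O)C=C(C)C | intermediate
20 | (1S,2S,6S)-2-hydroxy-3-methyl-6-{(3R)-6-methyl-3-[(3-methylbut-2-enoyl)oxy]hepta-1,5-dien-2-yl}cyclohex-3-en-1-yl 3-methylbut-2-enoate | C=C([C@@H](CC=C(C)C)OC(=O)C=C(C)C)[C@@H]1CC=C(C)[C@H](O)[C@H]1OC(=O)C=C(C)C | intermediate
21 | (1R,2R,3S,4S,6S)-2-hydroxy-1-methyl-4-{(3R)-6-methyl-3-[(3-methylbut-2-enoyl)oxy]hepta-1,5-dien-2-yl}-7-oxabicyclo[4.1.0]heptan-3-yl 3-methylbut-2-enoate | C=C([C@@H](CC=C(C)C)OC(=O)C=C(C)C)[C@@H]1C[C@@H]2O[C@]2(C)[C@H](O)[C@H]1OC(=O)C=C(C)C | intermediate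
22 | (1S,3S,4S,6S)-1-methyl-4-{(3R)-6-methyl-3-[(3-methylbut-2-enoyl)oxy]hepta-1,5-dien-2-yl}-2-oxo-7-oxabicyclo[4.1.0]heptan-3-yl 3-methylbut-2-enoate | C=C([C@@H](CC=C(C)C)OC(=O)C=C(C)C)[C@@H]1C[C@@H]2O[C@]2(C)C(=O)[C@H]1OC(=O)C=C(C)C | target

**Step count and risks**

Total step count: 15. Longest linear sequence: 14 (steps 1 to 9 and 11 to 15; step 10 is a one-step branch).

Step 8 (ring closure). What may go wrong: conjugate reduction of the enal ketyl, E/Z scrambling of the enal radical anion followed by intermolecular coupling, or weak control of C6. The fallback replaces the reductive coupling by a redox-neutral umpolung. It sets out from dialdehyde 12: an intramolecular N-heterocyclic-carbene-catalysed benzoin reaction (2-(pentafluorophenyl)-6,7-dihydro-5H-pyrrolo[2,1-c][1,2,4]triazol-2-ium tetrafluoroborate, NaOAc as a weak base, CH2Cl2, rt) should let the Breslow intermediate of the conjugated aldehyde C1 add to C6. This gives the conjugated ketol directly and comes back to the route at hydroxy enone 14, passing by 13 and step 9. It makes no new compound (F0).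

Step 11 (side-chain union). What may go wrong: poor facial selectivity at C9, which lies remote from the ring stereocentres and depends on the chiral chromium complex alone, or reduction of the ketol by the low-valent metals. The fallback moves the bond formed from C7–C9 to C9–C10 and sets C9 by a stoichiometric chiral allylborane. It sets out from 14: palladium-catalysed reductive carbonylation (Pd(PPh3)4, CO, Bu3SnH added slowly, toluene, 50 °C) should give 2-[(1S,6S)-6-hydroxy-4-methyl-5-oxocyclohex-3-en-1-yl]prop-2-enal F1. Brown allylation with the B-allyldiisopinocampheylborane antipode matched to the (R)-carbinol (Et2O, −78 °C, ethanolamine work-up) should add to the aldehyde only and give (5S,6S)-6-hydroxy-5-[(3R)-3-hydroxyhexa-1,5-dien-2-yl]-2-methylcyclohex-2-en-1-one F2. Cross-metathesis with 2-methylbut-2-ene (second-generation Grubbs catalyst RuCl2(H2IMes)(PCy3)(=CHPh), CH2Cl2, 40 °C) should turn the terminal vinyl group into the prenyl terminus, and the fallback comes back to the route at 17.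

Step 13 (1,2-reduction). What may go wrong: poor facial selectivity of hydride delivery to C1, which would misdirect the epoxidation of step 14, or acyl migration from O6 to O1 in the basic medium. The fallback moves the control element from the substrate to a chiral catalyst. It sets out from enone 19: Corey–Bakshi–Shibata reduction ((S)- or (R)-2-methyl-CBS-oxazaborolidine matched to the required face, catecholborane, toluene, −78 °C, non-basic) should deliver the hydride under reagent control and comes back to the route at 20. It makes no new compound (F0).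

**Further compounds**

F0 | step 8 | none | none
F1 | step 11 | 2-[(1S,6S)-6-hydroxy-4-methyl-5-oxocyclohex-3-en-1-yl]prop-2-enal | C=C(C=O)[C@@H]1CC=C(C)C(=O)[C@H]1O
F2 | step 11 | (5S,6S)-6-hydroxy-5-[(3R)-3-hydroxyhexa-1,5-dien-2-yl]-2-methylcyclohex-2-en-1-one | C=C([C@@H](CC=C)O)[C@@H]1CC=C(C)C(=O)[C@H]1O
F0 | step 13 | none | none
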